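**Retrosynthetic overview**
1. Feature: in ring C (the seven-membered lactone) the ester oxygen lies between the lactone carbonyl carbon, which sits on ring A (the formyl phenol ring), and the ring B carbon next to the ring B methyl group. Without this one oxygen, rings A and B and the diaryl ether oxygen form a xanthone with methyl groups at both peri positions (C1, C8), and each aryl half is an orcinol unit; ring D is the gem-dimethylpyranone on ring B.
2. Key disconnection: this oxygen goes in last, by a Baeyer–Villiger-type one-atom ring expansion of the O-methylated xanthone (9-methoxyxanthylium ion, peroxide adduct at C9, shift of ring B from C9 to oxygen). Ring A is masked as aryl acetate and formyl diacetate.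
3. The xanthone comes from a benzophenone by aryl ether closure, the formyl group from a Duff reaction beside the ring A phenol, and the benzophenone from a ring B carboxylic acid and 3,5-dimethoxytoluene (Friedel–Crafts).
4. The ring B acid comes from 3,5-dimethoxytoluene and 3-methylbut-2-enoyl chloride (acylation, oxa-Michael closure of ring D), then formylation and oxidation.
5. Ring order: D, then the six-membered pyranone ring of the xanthone, then its expansion to ring C; rings A and B are both bought as 3,5-dimethoxytoluene.

Key step: step 8

Remark: both orcinol units are used as dimethyl ethers, because free orcinol is acylated at two different positions whereas the ethers direct both C–C bond formations beside the arene methyl group. Chromanone locants are used up to step 4; from step 5 on, xanthone locants are used (C9 carbonyl carbon, O10 ring oxygen, ring A C1–C4, ring B C5–C8).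

**Step 1**
Reactants: 1 3,5-dimethoxytoluene; 2 3-methylbut-2-enoyl chloride
Product: 5 7-methoxy-2,2,5-trimethylchroman-4-one, via dimethoxyaryl enone 3 (not isolated), via hydroxyaryl enone 4 (not isolated)
Conditions: AlCl3 (2.5 equiv), CH2Cl2, 0 °C to reflux; 1 M HCl; then K2CO3, MeOH, rt
Reagents that add atoms: none
Why: Friedel–Crafts acylation of 1 should go to C2 (beside the methyl group, para to a methoxy group), the site at which this arene is acetylated and formylated; AlCl3 held by the new ketone then cleaves only the ortho methyl ether, and the phenol closes ring D by 6-endo oxa-Michael addition to the enone.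

**Step 2**
Reactants: 5 7-methoxy-2,2,5-trimethylchroman-4-one
Product: 6 7-methoxy-2,2,5-trimethyl-4-oxochroman-6-carbaldehyde
Conditions: Cl2CHOMe (1.5 equiv), TiCl4 (2.5 equiv), CH2Cl2, 0 °C to rt; ice-cold 1 M HCl
Reagents that add atoms: dichloromethyl methyl ether, COC(Cl)Cl (formyl carbon); water, O (formyl oxygen, on work-up)
Why: Rieche formylation is an electrophilic aromatic substitution that should enter at C6, which is ortho to the methoxy group and para to the ring oxygen, and not at C8 between the two oxygens, in line with the substitution of 2,4-dialkoxyaryl ketones at C5.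

**Step 3**
Reactants: 6 7-methoxy-2,2,5-trimethyl-4-oxochroman-6-carbaldehyde
Product: 7 7-methoxy-2,2,5-trimethyl-4-oxochroman-6-carboxylic acid
Conditions: NaClO2, NaH2PO4, 2-methylbut-2-ene, t-BuOH–H2O, rt
Reagents that add atoms: sodium chlorite NaClO2, [Na+].[O-]Cl=O
Why: Pinnick oxidation converts the hindered aryl aldehyde into the acid without touching the ketone, and the alkene scavenger takes up hypochlorous acid before it can chlorinate C8.

**Step 4**
Reactants: 7 7-methoxy-2,2,5-trimethyl-4-oxochroman-6-carboxylic acid; 1 3,5-dimethoxytoluene (1.5 equiv)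
Product: 9 6-(2,4-dimethoxy-6-methylbenzoyl)-7-methoxy-2,2,5-trimethylchroman-4-one, via mixed anhydride 8 (not isolated)
Conditions: (CF3CO)2O (3 equiv), CH2Cl2, 0 °C to rt
Reagents that add atoms: none
Why: the 2,6-disubstituted acid should ionise from its mixed trifluoroacetic anhydride to a linear acylium ion, which acylates 1 at C2 (Friedel–Crafts acylation, same site as in step 1), so the benzophenone with four ortho substituents can form despite the crowding; the excess of 1 guards against a second acylation.

**Step 5**
Reactants: 9 6-(2,4-dimethoxy-6-methylbenzoyl)-7-methoxy-2,2,5-trimethylchroman-4-one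
Product: 11 9-hydroxy-2,2,5,7-tetramethyl-2,3-dihydropyrano[3,2-b]xanthene-4,6-dione (the 3-hydroxy-1,8-dimethylxanthone carrying ring D at C6–C7), via trihydroxybenzophenone 10 (not isolated)
Conditions: pyridine·HCl (melt, 20 equiv), 185 °C; then H2O
Reagents that add atoms: none
Why: pyridinium chloride cleaves the three aryl methyl ethers by attack of chloride at methyl, and the 2,2'-dihydroxybenzophenone should close the pyranone ring by addition–elimination at the oxygen-bearing ring B carbon (ortho to the diaryl ketone, para to the ring D ketone) with loss of water, the classical demethylative xanthone synthesis; ring D, if it opens to the enone in the melt, recloses.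

**Step 6**
Reactants: 11 hydroxy xanthone
Product: 12 9-hydroxy-2,2,5,7-tetramethyl-4,6-dioxo-3,4-dihydro-2H,6H-pyrano[3,2-b]xanthene-10-carbaldehyde (formyl group at xanthone C4)
Conditions: (CH2)6N4 (3 equiv), CF3CO2H, 85 °C; then 3 M HCl, 60 °C
Reagents that add atoms: hexamethylenetetramine, C1N2CN3CN1CN(C2)C3 (formyl carbon); water, O (formyl oxygen)
Why: the Duff formylation is delivered ortho to the free phenol, and of the two ortho sites C4 (between the hydroxyl and O10) should be taken rather than C2 beside the peri methyl group, as 7-hydroxychromones and 7-hydroxycoumarins are formylated at C8; ring B has no phenol and carries two carbonyl groups.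

**Step 7**
Reactants: 12 hydroxy aldehyde
Product: 13 10-(diacetoxymethyl)-2,2,5,7-tetramethyl-4,6-dioxo-3,4-dihydro-2H,6H-pyrano[3,2-b]xanthen-9-yl acetate
Conditions: Ac2O, H2SO4 (cat.), 0 °C to rt
Reagents that add atoms: acetic anhydride, CC(=O)OC(C)=O
Why: acid-catalysed acetylation esterifies the phenol and turns the aldehyde into its geminal diacetate (acylal formation), which keeps the formyl group away from peroxide and makes ring A electron-poor.

**Step 8**
Reactants: 13 xanthone triacetate
Product: 18 O-acetylmollicellin B formyl diacetate, via methoxyxanthylium tetrafluoroborate 14 (not isolated), via hydroperoxy ketal 15 (not isolated), via trifluoroacetyl perester 16 (not isolated), via methoxydioxocarbenium tetrafluoroborate 17 (not isolated)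
Conditions: Me3OBF4 (1.1 equiv), ClCH2CH2Cl, 40 °C; then urea·H2O2 (1.1 equiv), 0 °C; then (CF3CO)2O (2.5 equiv), −20 to 0 °C; then Me2S, 0 °C to rt
Reagents that add atoms: urea–hydrogen peroxide, NC(N)=O.OO (one peroxide oxygen becomes the ester oxygen)
Why: Proposed new method: trimethyloxonium ion should methylate the xanthone carbonyl oxygen, the only oxygen of 13 whose alkylation gives an aromatic xanthylium ion, and this cation takes up H2O2 at C9 to give the peroxy ketal 15; trifluoroacetylation of its OOH group makes it a Criegee perester 16, in which the ring B carbon bonded to C9 shifts to the peroxide oxygen as trifluoroacetate leaves, and the cyclic methoxydioxocarbenium ion 17 gives its methyl group to Me2S to leave the lactone. The closest known reactions are the Baeyer–Villiger oxidation of diaryl ketones (for which urea·H2O2 with trifluoroacetic anhydride is a usual water-free oxidant), the Criegee rearrangement of tertiary peresters, the Hock rearrangement of triarylmethyl hydroperoxides and the peroxide cleavage of flavylium salts; peracids alone leave the xanthone carbonyl untouched, which is why it is first turned into a cation. Ring C is not closed end to end but arises by one-atom expansion of the six-membered pyranone ring (1,2-shift of an aryl carbon from carbon to oxygen), and no stereocentre remains, since C9 of the peroxide adducts is formed racemic and ends as the trigonal lactone carbon. Two selectivities are needed: methylation at the xanthone and not at the ring D carbonyl, which rests on the higher basicity of the pyranone oxygen and on the use of about one equivalent of oxonium salt, and migration of ring B and not ring A, which rests on the ring D alkoxy oxygen para to the migrating carbon as against the weakly donating acetoxy group and the electron-withdrawing diacetoxymethyl group on ring A. The two peri methyl groups press on C9, so going from the crowded tetrahedral centre in the six-membered ring to the seven-membered lactone releases strain, and the exclusion of water keeps the acylal intact and keeps ion 17 from opening to a seco methyl ester.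

**Step 9**
Reactants: 18 O-acetylmollicellin B formyl diacetate
Product: 19 mollicellin B
Conditions: 1 M H2SO4, acetone–H2O, 50 °C
Reagents that add atoms: water, O (formyl oxygen)
Why: acid-catalysed hydrolysis should remove the acylal and then the aryl acetate ortho to the freed formyl group, while the lactone, whose carbonyl carbon is flanked by a methyl and an aryloxy group and whose ester oxygen sits beside the ring B methyl group, is too shielded for acyl–oxygen cleavage under these mild conditions.

**Compound list**
1 | 3,5-dimethoxytoluene | Cc1cc(OC)cc(OC)c1 | starting material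
2 | 3-methylbut-2-enoyl chloride | CC(C)=CC(Cl)=O | starting material
3 | 1-(2,4-dimethoxy-6-methylphenyl)-3-methylbut-2-en-1-one | CC(C)=CC(=O)c1c(C)cc(OC)cc1OC | intermediate (not isolated)
4 | 1-(2-hydroxy-4-methoxy-6-methylphenyl)-3-methylbut-2-en-1-one | CC(C)=CC(=O)c1c(C)cc(OC)cc1O | intermediate (not isolated)
5 | 7-methoxy-2,2,5-trimethylchroman-4-one | COc1cc(C)c2C(=O)CC(C)(C)Oc2c1 | intermediate
6 | 7-methoxy-2,2,5-trimethyl-4-oxochroman-6-carbaldehyde | COc1cc2OC(C)(C)CC(=O)c2c(C)c1C=O | intermediate
7 | 7-methoxy-2,2,5-trimethyl-4-oxochroman-6-carboxylic acid | COc1cc2OC(C)(C)CC(=O)c2c(C)c1C(=O)O | intermediate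
8 | mixed anhydride of 7 with trifluoroacetic acid | COc1cc2OC(C)(C)CC(=O)c2c(C)c1C(=O)OC(=O)C(F)(F)F | intermediate (not isolated)
9 | 6-(2,4-dimethoxy-6-methylbenzoyl)-7-methoxy-2,2,5-trimethylchroman-4-one | COc1cc(C)c(c(OC)c1)C(=O)c1c(C)c2C(=O)CC(C)(C)Oc2cc1OC | intermediate
10 | 6-(2,4-dihydroxy-6-methylbenzoyl)-7-hydroxy-2,2,5-trimethylchroman-4-one | Oc1cc(C)c(c(O)c1)C(=O)c1c(C)c2C(=O)CC(C)(C)Oc2cc1O | intermediate (not isolated)
11 | 9-hydroxy-2,2,5,7-tetramethyl-2,3-dihydropyrano[3,2-b]xanthene-4,6-dione | Oc1cc(C)c2C(=O)c3c(C)c4C(=O)CC(C)(C)Oc4cc3Oc2c1 | intermediate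
12 | 9-hydroxy-2,2,5,7-tetramethyl-4,6-dioxo-3,4-dihydro-2H,6H-pyrano[3,2-b]xanthene-10-carbaldehyde | O=Cc1c(O)cc(C)c2C(=O)c3c(C)c4C(=O)CC(C)(C)Oc4cc3Oc12 | intermediate
13 | 10-(diacetoxymethyl)-2,2,5,7-tetramethyl-4,6-dioxo-3,4-dihydro-2H,6H-pyrano[3,2-b]xanthen-9-yl acetate (key-step precursor) | CC(=O)Oc1cc(C)c2C(=O)c3c(C)c4C(=O)CC(C)(C)Oc4cc3Oc2c1C(OC(C)=O)OC(C)=O | intermediate
14 | 9-methoxyxanthylium tetrafluoroborate of 13 (methyl on the former carbonyl oxygen) | CC(=O)Oc1cc(C)c2c(OC)c3c(C)c4C(=O)CC(C)(C)Oc4cc3[o+]c2c1C(OC(C)=O)OC(C)=O.F[B-](F)(F)F | intermediate (not isolated)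
15 | 9-hydroperoxy-9-methoxy-9H-xanthene adduct (racemic at C9) | CC(=O)Oc1cc(C)c2c(c1C(OC(C)=O)OC(C)=O)Oc1cc3OC(C)(C)CC(=O)c3c(C)c1C2(OC)OO | intermediate (not isolated)
16 | O-trifluoroacetyl perester of 15 (racemic at C9) | CC(=O)Oc1cc(C)c2c(c1C(OC(C)=O)OC(C)=O)Oc1cc3OC(C)(C)CC(=O)c3c(C)c1C2(OC)OOC(=O)C(F)(F)F | intermediate (not isolated)
17 | seven-membered cyclic methoxydioxocarbenium tetrafluoroborate | CC(=O)Oc1cc(C)c2c(c1C(OC(C)=O)OC(C)=O)Oc1cc3OC(C)(C)CC(=O)c3c(C)c1OC2=[O+]C.F[B-](F)(F)F | intermediate (not isolated)
18 | O-acetylmollicellin B formyl diacetate (key-step product) | CC(=O)Oc1cc(C)c2C(=O)Oc3c(C)c4C(=O)CC(C)(C)Oc4cc3Oc2c1C(OC(C)=O)OC(C)=O | intermediate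
19 | mollicellin B | Cc1cc(O)c(C=O)c2c1C(=O)Oc1c(cc3c(c1C)C(=O)CC(C)(C)O3)O2 | target

**Step count and risks**
Total steps: 9. Longest linear sequence: 9 steps (1 and 2 to 19; 1 enters a second time in step 4).

Steps most likely to fail:

1. Step 8. The methyl group may be taken up slowly, because both peri methyl groups shield the xanthone oxygen, or it may go to the ring D carbonyl. The peroxide adduct may fall back to the xanthone, ring A may shift instead of ring B, or free peracid may oxidise the ring D aryl ketone. The fallback uses known reactions only, sets out from aldehyde 6 and comes back at 19; it gives up the xanthone and puts the ester oxygen on ring B before the rings are joined. Dakin-type Baeyer–Villiger oxidation of 6 (mCPBA, CH2Cl2; then K2CO3, MeOH) should give 6-hydroxy-7-methoxy-2,2,5-trimethylchroman-4-one F1, and BBr3 (CH2Cl2, −78 to 0 °C) then frees the catechol 6,7-dihydroxy-2,2,5-trimethylchroman-4-one F2. Esterification with everninic acid (2-hydroxy-4-methoxy-6-methylbenzoic acid, a catalogue compound; DCC, CH2Cl2) at the more acidic 7-hydroxyl gives the depside 6-hydroxy-2,2,5-trimethyl-4-oxochroman-7-yl 2-hydroxy-4-methoxy-6-methylbenzoate F3. K2CO3 in DMSO should bring about the Smiles rearrangement: the ring A phenoxide attacks the ester-bearing ring B carbon, which is para to the ring D ketone, and an ester on the neighbouring oxygen would first move over by acyl shift. This gives the diaryl ether acid 2-[(6-hydroxy-2,2,5-trimethyl-4-oxochroman-7-yl)oxy]-4-methoxy-6-methylbenzoic acid F4, and lactonisation (DCC, toluene) closes ring C to the deformyl O-methyl depsidone F5. BBr3 at low temperature gives the phenol deformylmollicellin B F6, and ortho-formylation (Cl2CHOMe, TiCl4, CH2Cl2, 0 °C) between the hydroxyl and the diaryl ether oxygen, the site at which orsellinates are formylated, gives 19.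

2. Step 2. The formyl group may enter at C8, or the reaction may stall because the ketone complexed to TiCl4 deactivates the ring. The fallback sets out from acid chloride 2 and comes back at acid 7; it brings the carboxyl carbon in from the start. 2 acylates methyl 2,4-dimethoxy-6-methylbenzoate (a catalogue compound; AlCl3, CH2Cl2, 0 °C to rt) at C5, the only free position that is not flanked by two methoxy groups. Loss of the methyl ether beside the new ketone and oxa-Michael closure give methyl 7-methoxy-2,2,5-trimethyl-4-oxochroman-6-carboxylate F7. The hindered ester is then cleaved at the methyl carbon (LiI, pyridine, reflux) to 7.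

3. Step 5. At 185 °C in the acid melt ring D may open and degrade, the hindered electron-rich ketone may lose its aroyl group by protodeacylation, or the closure may stay incomplete. The fallback sets out from benzophenone 9 and comes back at 11; it replaces the acid fusion by a staged, base-mediated closure. BCl3 (CH2Cl2, −78 to 0 °C) removes one methyl ether ortho to the diaryl ketone, expected on ring A, to give 6-(2-hydroxy-4-methoxy-6-methylbenzoyl)-7-methoxy-2,2,5-trimethylchroman-4-one F8; the other regioisomer would close to the same xanthone. K2CO3 in DMF at 100 °C closes the pyranone ring by addition–elimination at the methoxy-bearing ring B carbon, giving 9-methoxy-2,2,5,7-tetramethyl-2,3-dihydropyrano[3,2-b]xanthene-4,6-dione F9. BBr3 (CH2Cl2, −78 to 0 °C) then cleaves the remaining methyl ether to 11.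

**Further compounds**
F1 | step 8 | 6-hydroxy-7-methoxy-2,2,5-trimethylchroman-4-one | COc1cc2OC(C)(C)CC(=O)c2c(C)c1O
F2 | step 8 | 6,7-dihydroxy-2,2,5-trimethylchroman-4-one | Oc1cc2OC(C)(C)CC(=O)c2c(C)c1O
F3 | step 8 | 6-hydroxy-2,2,5-trimethyl-4-oxochroman-7-yl 2-hydroxy-4-methoxy-6-methylbenzoate | COc1cc(C)c(c(O)c1)C(=O)Oc1cc2OC(C)(C)CC(=O)c2c(C)c1O
F4 | step 8 | 2-[(6-hydroxy-2,2,5-trimethyl-4-oxochroman-7-yl)oxy]-4-methoxy-6-methylbenzoic acid | COc1cc(C)c(C(=O)O)c(Oc2cc3OC(C)(C)CC(=O)c3c(C)c2O)c1
F5 | step 8 | deformyl O-methyl mollicellin B (depsidone methyl ether) | COc1cc(C)c2C(=O)Oc3c(C)c4C(=O)CC(C)(C)Oc4cc3Oc2c1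
F6 | step 8 | deformylmollicellin B (depsidone phenol) | Oc1cc(C)c2C(=O)Oc3c(C)c4C(=O)CC(C)(C)Oc4cc3Oc2c1
F7 | step 2 | methyl 7-methoxy-2,2,5-trimethyl-4-oxochroman-6-carboxylate | COC(=O)c1c(C)c2C(=O)CC(C)(C)Oc2cc1OC
F8 | step 5 | 6-(2-hydroxy-4-methoxy-6-methylbenzoyl)-7-methoxy-2,2,5-trimethylchroman-4-one | COc1cc(C)c(c(O)c1)C(=O)c1c(C)c2C(=O)CC(C)(C)Oc2cc1OC
F9 | step 5 | 9-methoxy-2,2,5,7-tetramethyl-2,3-dihydropyrano[3,2-b]xanthene-4,6-dione | COc1cc(C)c2C(=O)c3c(C)c4C(=O)CC(C)(C)Oc4cc3Oc2c1
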